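**Retrosynthetic overview**
1. Last C–C bond: B-alkyl Suzuki–Miyaura coupling of homofarnesyl-9-BBN 18 (from farnesol-derived tetraene 17) with the (Z)-2-bromoallyl unit of butenolide 14; retention gives the (E)-olefin, and desilylation ends the route.
2. Butenolide (the only ring of the target, formed after a transient cyclopropene): one-flask formal (3+2) of terminal alkyne 11 with tert-butyl diazoacetate 12. A rhodium carbenoid (2+1) addition gives cyclopropene 13, then gold-triggered ring opening lets the ester carbonyl oxygen close onto the former alkyne CH, forming the ring O–CH2 bond with loss of isobutene.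
3. Enabling feature: ring atoms O1–C2(=O)–C3 are a carbalkoxycarbene and C4–C5 an alkyne. C5 is an unsubstituted CH2 and C4 carries the only ring substituent, so a terminal propargylic alkyne maps on with the right regiochemistry; the carbinol stereocentre is exocyclic and is set beforehand.
4. Alkyne 11 from 3-(trimethylsilyl)propynal 1: Brown allylboration sets the (R)-carbinol, then alkene cleavage, a Z-selective bromo-Wittig reaction and DIBAL-H reduction.

Key step: step 8

Remark on the chemistry: the target carbinol is (R) and the hydroxymethyl-bearing olefin is (E), i.e. the homofarnesyl group is cis to the CH2 leading to the carbinol. Ylide 7 is taken as purchasable; otherwise it is made in one operation from ethyl (triphenylphosphoranylidene)acetate, Br2 and Et3N.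

**Step 1**
Reactants: 1 3-(trimethylsilyl)prop-2-ynal
Product: 3 (3R)-1-(trimethylsilyl)hex-5-en-1-yn-3-ol, via borinate ester 2 (not isolated)
Conditions: (+)-Ipc2BOMe (the (−)-α-pinene series), allylMgBr, Et2O, 0 °C to rt, Mg salts filtered off; 1, Et2O, −100 °C; then 3 M NaOH, 30% H2O2, rt
Reagents that add atoms: allylmagnesium bromide (C=CC[Mg]Br)
Why: Brown asymmetric allylboration through a closed chair transition state, in which the isopinocampheyl groups of the (−)-α-pinene-derived B-allyl reagent should direct the allyl group to the Re face of the ynal and so set the (R)-carbinol, the only stereocentre of the target.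

**Step 2**
Reactants: 3 (3R)-1-(trimethylsilyl)hex-5-en-1-yn-3-ol
Product: 4 tert-butyldimethyl{[(3R)-1-(trimethylsilyl)hex-5-en-1-yn-3-yl]oxy}silane
Conditions: TBSCl, imidazole, DMF, rt
Reagents that add atoms: tert-butyldimethylsilyl chloride (CC(C)(C)[Si](C)(C)Cl)
Why: Standard imidazole-promoted O-silylation of a secondary propargylic alcohol, which does not touch the stereocentre.

**Step 3**
Reactants: 4 tert-butyldimethyl{[(3R)-1-(trimethylsilyl)hex-5-en-1-yn-3-yl]oxy}silane
Product: 6 (3R)-3-[(tert-butyldimethylsilyl)oxy]-5-(trimethylsilyl)pent-4-ynal, via vicinal diol 5 (not isolated)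
Conditions: OsO4 (cat.), NaIO4, 2,6-lutidine, dioxane/H2O, rt
Reagents that add atoms: osmium tetroxide (O=[Os](=O)(=O)=O), re-oxidised by sodium periodate ([Na+].[O-][I](=O)(=O)=O)
Why: Lutidine-buffered Johnson–Lemieux cleavage, in which OsO4 should dihydroxylate the monosubstituted alkene far faster than the silylalkyne and periodate cleaves the diol under near-neutral conditions that avoid β-elimination of the silyloxy group.

**Step 4**
Reactants: 6 (3R)-3-[(tert-butyldimethylsilyl)oxy]-5-(trimethylsilyl)pent-4-ynal; 7 ethyl 2-bromo-2-(triphenylphosphoranylidene)acetate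
Product: 8 ethyl (2Z,5R)-2-bromo-5-[(tert-butyldimethylsilyl)oxy]-7-(trimethylsilyl)hept-2-en-6-ynoate
Conditions: CH2Cl2, rt to 40 °C
Reagents that add atoms: none
Why: Wittig olefination with a stabilised α-bromo ylide should place the ester trans to the chain, so bromine ends cis to C4 ((Z)-bromoenoate), the geometry that later puts the homofarnesyl group cis to the carbinol-bearing CH2.

**Step 5**
Reactants: 8 ethyl (2Z,5R)-2-bromo-5-[(tert-butyldimethylsilyl)oxy]-7-(trimethylsilyl)hept-2-en-6-ynoate
Product: 9 (2Z,5R)-2-bromo-5-[(tert-butyldimethylsilyl)oxy]-7-(trimethylsilyl)hept-2-en-6-yn-1-ol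
Conditions: DIBAL-H, CH2Cl2, −78 °C; aq. Rochelle salt
Reagents that add atoms: none
Why: DIBAL-H 1,2-reduction of an α,β-unsaturated ester to the allylic alcohol at low temperature should leave the vinyl bromide, silylalkyne and silyl ether untouched.

**Step 6**
Reactants: 9 (2Z,5R)-2-bromo-5-[(tert-butyldimethylsilyl)oxy]-7-(trimethylsilyl)hept-2-en-6-yn-1-ol
Product: 10 (3R,5Z)-6-bromo-3,7-bis[(tert-butyldimethylsilyl)oxy]-1-(trimethylsilyl)hept-5-en-1-yne
Conditions: TBSCl, imidazole, CH2Cl2, rt
Reagents that add atoms: tert-butyldimethylsilyl chloride (CC(C)(C)[Si](C)(C)Cl)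
Why: Silylation of the primary allylic alcohol removes the only O–H bond the carbenoid of step 8 could insert into, and gives two silyl ethers that can leave together at the end.

**Step 7**
Reactants: 10 (3R,5Z)-6-bromo-3,7-bis[(tert-butyldimethylsilyl)oxy]-1-(trimethylsilyl)hept-5-en-1-yne
Product: 11 (3R,5Z)-6-bromo-3,7-bis[(tert-butyldimethylsilyl)oxy]hept-5-en-1-yne
Conditions: K2CO3 (cat.), MeOH, 0 °C to rt
Reagents that add atoms: none
Why: Methoxide-catalysed protodesilylation of the C(sp)–SiMe3 bond is much faster than cleavage of the O–TBS ethers and should unmask the terminal alkyne that fixes the regiochemistry of step 8.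

**Step 8**
Reactants: 11 (3R,5Z)-6-bromo-3,7-bis[(tert-butyldimethylsilyl)oxy]hept-5-en-1-yne; 12 tert-butyl diazoacetate
Product: 14 4-{(1R,3Z)-4-bromo-1,5-bis[(tert-butyldimethylsilyl)oxy]pent-3-en-1-yl}furan-2(5H)-one, via cyclopropene ester 13 (not isolated)
Conditions: Rh2(OAc)4 (cat.), 12 by syringe pump, CH2Cl2, rt; then Ph3PAuNTf2 (cat.), CH2Cl2, rt
Reagents that add atoms: none
Why: The divalent-rhodium carbenoid from 12 adds (2+1) to the terminal alkyne to give cyclopropene 13, whose two ring epimers converge; the cationic monovalent gold complex then binds the unsubstituted ring CH, the CH–CH(CO2tBu) σ-bond opens to a gold-stabilised allyl cation/vinyl carbene, the ester carbonyl oxygen attacks the gold-bearing terminus, and loss of isobutene with protodeauration should give the 2(5H)-furanone. The closest known reaction types are the Rh2(OAc)4-catalysed cyclopropenation of 1-alkynes with diazoacetates and the metal-catalysed ring-opening cycloisomerisation of cycloprop-2-ene-1-carboxylates to 2-alkoxyfurans or, from tert-butyl esters with cationic gold, to butenolides, so the sequence is a formal (3+2) of alkyne and carbalkoxycarbene. The three-membered ring closes by concerted carbene addition, and the lactone closes as a five-membered ring by 1,5 O–C cyclisation of the Z-vinyl carbene, which forms the ring O–CH2 bond while the cyclopropene is consumed. No new stereocentre survives, because the ring CH of 13 is destroyed, and the silyl-protected (R)-carbinol is exocyclic and takes no part. The step needs chemoselectivity for the alkyne, which the electron-poor, hindered, trisubstituted bromoalkene and the absence of O–H bonds should secure. It also needs opening with gold on the unsubstituted carbon and the ester cis to that carbon, which the terminal alkyne (positive charge develops at the substituted carbon) and the bulk of the silyloxyalkyl group (the ester turns away from it) should secure.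

**Step 9**
Reactants: 15 (2E,6E)-farnesol
Product: 16 (2E,6E)-farnesal
Conditions: TEMPO (cat.), PhI(OAc)2, CH2Cl2, rt
Reagents that add atoms: none
Why: Oxoammonium-mediated oxidation of a primary allylic alcohol should stop at the enal without over-oxidation or isomerisation of the 2,3-double bond.

**Step 10**
Reactants: 16 (2E,6E)-farnesal
Product: 17 (3E,7E)-4,8,12-trimethyltrideca-1,3,7,11-tetraene
Conditions: Ph3PCH3Br, n-BuLi, THF, 0 °C; then 16, −78 °C to rt
Reagents that add atoms: methyltriphenylphosphonium bromide (C[P+](c1ccccc1)(c1ccccc1)c1ccccc1.[Br-])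
Why: Wittig methylenation of the enal with the non-stabilised ylide should give the terminal diene and leave the trisubstituted olefins and their geometry unchanged.

**Step 11**
Reactants: 14 4-{(1R,3Z)-4-bromo-1,5-bis[(tert-butyldimethylsilyl)oxy]pent-3-en-1-yl}furan-2(5H)-one; 17 (3E,7E)-4,8,12-trimethyltrideca-1,3,7,11-tetraene
Product: 19 4-{(1R,3E,7E,11E)-1-[(tert-butyldimethylsilyl)oxy]-4-{[(tert-butyldimethylsilyl)oxy]methyl}-8,12,16-trimethylheptadeca-3,7,11,15-tetraen-1-yl}furan-2(5H)-one, via alkylborane 18 (not isolated)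
Conditions: 17, 9-BBN, THF, 0 °C to rt; then aq. K3PO4, 14, Pd(dppf)Cl2·CH2Cl2 (cat.), AsPh3, DMF/THF, rt to 40 °C
Reagents that add atoms: none
Why: B-alkyl Suzuki–Miyaura coupling, in which 9-BBN should hydroborate only the monosubstituted terminal alkene (anti-Markovnikov) and the alkylborane should couple with the vinyl bromide with retention, giving the (E)-olefin with the homofarnesyl group cis to the carbinol-bearing CH2.

**Step 12**
Reactants: 19 4-{(1R,3E,7E,11E)-1-[(tert-butyldimethylsilyl)oxy]-4-{[(tert-butyldimethylsilyl)oxy]methyl}-8,12,16-trimethylheptadeca-3,7,11,15-tetraen-1-yl}furan-2(5H)-one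
Product: 20 hippolide C, 4-[(1R,3E,7E,11E)-1-hydroxy-4-(hydroxymethyl)-8,12,16-trimethylheptadeca-3,7,11,15-tetraen-1-yl]furan-2(5H)-one
Conditions: HF·pyridine, pyridine, THF, 0 °C to rt
Reagents that add atoms: none
Why: Pyridine-buffered fluoride cleavage of both Si–O bonds avoids the basic conditions that could enolise the butenolide through its γ-positions and should leave the polyene and the carbinol configuration intact.

**Compound list**
1 | 3-(trimethylsilyl)prop-2-ynal | C[Si](C)(C)C#CC=O | starting material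
2 | (3R)-1-(trimethylsilyl)hex-5-en-1-yn-3-yl bis[(1S,2R,3S,5S)-isopinocampheyl]borinate | C=CC[C@@H](OB([C@H]1C[C@H]2C[C@@H]([C@@H]1C)C2(C)C)[C@H]1C[C@H]2C[C@@H]([C@@H]1C)C2(C)C)C#C[Si](C)(C)C | intermediate (not isolated)
3 | (3R)-1-(trimethylsilyl)hex-5-en-1-yn-3-ol | C=CC[C@@H](O)C#C[Si](C)(C)C | intermediate
4 | tert-butyldimethyl{[(3R)-1-(trimethylsilyl)hex-5-en-1-yn-3-yl]oxy}silane | C=CC[C@@H](O[Si](C)(C)C(C)(C)C)C#C[Si](C)(C)C | intermediate
5 | (4R)-4-[(tert-butyldimethylsilyl)oxy]-6-(trimethylsilyl)hex-5-yne-1,2-diol (both C2 epimers) | OCC(O)C[C@@H](O[Si](C)(C)C(C)(C)C)C#C[Si](C)(C)C | intermediate (not isolated)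
6 | (3R)-3-[(tert-butyldimethylsilyl)oxy]-5-(trimethylsilyl)pent-4-ynal | O=CC[C@@H](O[Si](C)(C)C(C)(C)C)C#C[Si](C)(C)C | intermediate
7 | ethyl 2-bromo-2-(triphenylphosphoranylidene)acetate | CCOC(=O)C(Br)=P(c1ccccc1)(c1ccccc1)c1ccccc1 | starting material
8 | ethyl (2Z,5R)-2-bromo-5-[(tert-butyldimethylsilyl)oxy]-7-(trimethylsilyl)hept-2-en-6-ynoate | CCOC(=O)/C(Br)=C/C[C@@H](O[Si](C)(C)C(C)(C)C)C#C[Si](C)(C)C | intermediate
9 | (2Z,5R)-2-bromo-5-[(tert-butyldimethylsilyl)oxy]-7-(trimethylsilyl)hept-2-en-6-yn-1-ol | OC/C(Br)=C/C[C@@H](O[Si](C)(C)C(C)(C)C)C#C[Si](C)(C)C | intermediate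
10 | (3R,5Z)-6-bromo-3,7-bis[(tert-butyldimethylsilyl)oxy]-1-(trimethylsilyl)hept-5-en-1-yne | CC(C)(C)[Si](C)(C)OC/C(Br)=C/C[C@@H](O[Si](C)(C)C(C)(C)C)C#C[Si](C)(C)C | intermediate
11 | (3R,5Z)-6-bromo-3,7-bis[(tert-butyldimethylsilyl)oxy]hept-5-en-1-yne | CC(C)(C)[Si](C)(C)OC/C(Br)=C/C[C@@H](O[Si](C)(C)C(C)(C)C)C#C | intermediate
12 | tert-butyl diazoacetate | CC(C)(C)OC(=O)C=[N+]=[N-] | starting material
13 | tert-butyl 2-{(1R,3Z)-4-bromo-1,5-bis[(tert-butyldimethylsilyl)oxy]pent-3-en-1-yl}cycloprop-2-ene-1-carboxylate (both epimers at the ring CH) | CC(C)(C)[Si](C)(C)OC/C(Br)=C/C[C@@H](O[Si](C)(C)C(C)(C)C)C1=CC1C(=O)OC(C)(C)C | intermediate (not isolated)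
14 | 4-{(1R,3Z)-4-bromo-1,5-bis[(tert-butyldimethylsilyl)oxy]pent-3-en-1-yl}furan-2(5H)-one | CC(C)(C)[Si](C)(C)OC/C(Br)=C/C[C@@H](O[Si](C)(C)C(C)(C)C)C1=CC(=O)OC1 | intermediate
15 | (2E,6E)-farnesol | CC(C)=CCC/C(C)=C/CC/C(C)=C/CO | starting material
16 | (2E,6E)-farnesal | CC(C)=CCC/C(C)=C/CC/C(C)=C/C=O | intermediate
17 | (3E,7E)-4,8,12-trimethyltrideca-1,3,7,11-tetraene | CC(C)=CCC/C(C)=C/CC/C(C)=C/C=C | intermediate
18 | 9-[(3E,7E)-4,8,12-trimethyltrideca-3,7,11-trien-1-yl]-9-borabicyclo[3.3.1]nonane | CC(C)=CCC/C(C)=C/CC/C(C)=C/CCB1C2CCCC1CCC2 | intermediate (not isolated)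
19 | 4-{(1R,3E,7E,11E)-1-[(tert-butyldimethylsilyl)oxy]-4-{[(tert-butyldimethylsilyl)oxy]methyl}-8,12,16-trimethylheptadeca-3,7,11,15-tetraen-1-yl}furan-2(5H)-one | CC(C)=CCC/C(C)=C/CC/C(C)=C/CC/C(=C\C[C@@H](O[Si](C)(C)C(C)(C)C)C1=CC(=O)OC1)CO[Si](C)(C)C(C)(C)C | intermediate
20 | hippolide C, 4-[(1R,3E,7E,11E)-1-hydroxy-4-(hydroxymethyl)-8,12,16-trimethylheptadeca-3,7,11,15-tetraen-1-yl]furan-2(5H)-one | CC(C)=CCC/C(C)=C/CC/C(C)=C/CC/C(=C\C[C@@H](O)C1=CC(=O)OC1)CO | target

**Step count and risks**
Total step count: 12. Longest linear sequence: 10 (steps 1 to 8, 11 and 12).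

Steps most likely to fail:

Step 8. The carbenoid may be diverted into dimerisation, addition to the bromoalkene or ylide formation. The cyclopropene may also open at the substituted carbon or toward the E-vinyl carbene, leading to dienes or the 5-substituted lactone regioisomer, and traces of acid may remove a silyl group. The fallback sets out from 11 and closes the ring through the acyl C–O bond instead. Deprotonation with n-BuLi and trapping with methyl chloroformate (THF, −78 °C) should give methyl (4R,6Z)-7-bromo-4,8-bis[(tert-butyldimethylsilyl)oxy]oct-6-en-2-ynoate F1. Anti-hydroiodination with NaI in AcOH should give methyl (2Z,4R,6Z)-7-bromo-4,8-bis[(tert-butyldimethylsilyl)oxy]-3-iodoocta-2,6-dienoate F2, with iodine cis to the ester. Stille coupling of the more reactive vinyl iodide with (tributylstannyl)methanol and Pd(PPh3)4 (zerovalent palladium, dioxane, 80 °C) should give methyl (2E,4R,6Z)-7-bromo-4,8-bis[(tert-butyldimethylsilyl)oxy]-3-(hydroxymethyl)octa-2,6-dienoate F3, which should lactonise in the flask and return to the route at 14.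

Step 11. Hydroboration of the conjugated terminal alkene may be slow or unselective. The aqueous base may enolise the butenolide through its γ-positions (dimerisation, erosion of the silyloxy stereocentre), and slow oxidative addition into the hindered bromide may let protodeboronation win. The fallback is a base-free Negishi coupling that sets out from 17. Hydroboration with 9-BBN followed by NaOH/H2O2 should give (3E,7E)-4,8,12-trimethyltrideca-3,7,11-trien-1-ol F4. Treatment with I2, PPh3 and imidazole should give (3E,7E)-1-iodo-4,8,12-trimethyltrideca-3,7,11-triene F5. Insertion of activated zinc dust in DMA should give [(3E,7E)-4,8,12-trimethyltrideca-3,7,11-trien-1-yl]zinc iodide F6. Coupling of this reagent with 14 under PdCl2(dppf) catalysis in THF/DMA at rt should return to the route at 19.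

Step 1. The slim alkynyl substituent may give poor facial selectivity in the allylboration, and the oxidative work-up may erode the sensitive enynol. The fallback sets the stereocentre by reduction and starts from 1. Addition of allylmagnesium bromide should give racemic 1-(trimethylsilyl)hex-5-en-1-yn-3-ol F7. Oxidation with MnO2 in CH2Cl2 should give 1-(trimethylsilyl)hex-5-en-1-yn-3-one F8, which is used at once. Noyori transfer hydrogenation with RuCl[(R,R)-TsDPEN](p-cymene) in i-PrOH at rt should deliver hydride to the face that gives the (R)-propargylic alcohol and return to the route at 3.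

**Further compounds**
F1 | step 8 | methyl (4R,6Z)-7-bromo-4,8-bis[(tert-butyldimethylsilyl)oxy]oct-6-en-2-ynoate | CC(C)(C)[Si](C)(C)OC/C(Br)=C/C[C@@H](O[Si](C)(C)C(C)(C)C)C#CC(=O)OC
F2 | step 8 | methyl (2Z,4R,6Z)-7-bromo-4,8-bis[(tert-butyldimethylsilyl)oxy]-3-iodoocta-2,6-dienoate | CC(C)(C)[Si](C)(C)OC/C(Br)=C/C[C@@H](O[Si](C)(C)C(C)(C)C)/C(I)=C/C(=O)OC
F3 | step 8 | methyl (2E,4R,6Z)-7-bromo-4,8-bis[(tert-butyldimethylsilyl)oxy]-3-(hydroxymethyl)octa-2,6-dienoate | CC(C)(C)[Si](C)(C)OC/C(Br)=C/C[C@@H](O[Si](C)(C)C(C)(C)C)/C(CO)=C/C(=O)OC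
F4 | step 11 | (3E,7E)-4,8,12-trimethyltrideca-3,7,11-trien-1-ol | CC(C)=CCC/C(C)=C/CC/C(C)=C/CCO
F5 | step 11 | (3E,7E)-1-iodo-4,8,12-trimethyltrideca-3,7,11-triene | CC(C)=CCC/C(C)=C/CC/C(C)=C/CCI
F6 | step 11 | [(3E,7E)-4,8,12-trimethyltrideca-3,7,11-trien-1-yl]zinc iodide | CC(C)=CCC/C(C)=C/CC/C(C)=C/CC[Zn]I
F7 | step 1 | racemic 1-(trimethylsilyl)hex-5-en-1-yn-3-ol | C=CCC(O)C#C[Si](C)(C)C
F8 | step 1 | 1-(trimethylsilyl)hex-5-en-1-yn-3-one | C=CCC(=O)C#C[Si](C)(C)C
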